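The other capture product forms in a single encounter, the second nucleophile meeting the open intermediate, but the open intermediate has other exits, so I reckon what fraction of the charge leaves by this one.

| flask | starting material | first nucleophile | second nucleophile | capture agent | protic impurity | time | remark | temperature |
|---|---|---|---|---|---|---|---|---|
| oak | 26 mM | 4.00 equiv (fed, over 20 min) | 3.00 equiv | 1.30 mM | 26.0 mM | 25 min | the addition at −5 °C, then warmed to 25 °C; the feed brings no volume worth counting |  |
| maple | 26 mM (fed, over 20 min) | 4.00 equiv | 3.00 equiv | 1.30 mM | 26.0 mM | 25 min | all else is in the flask from the start; the feed brings no volume worth counting | 25 °C |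
| alder | 26 mM | 4.00 equiv | 3.00 equiv | 1.30 mM | 26.0 mM | 25 min | everything together at the start | 25 °C |
| birch | 26 mM | 4.00 equiv (fed, over 5.0 min) | 3.00 equiv | 1.30 mM | 26.0 mM | 25 min | all else is in the flask from the start; the feed brings no volume worth counting | 25 °C |
| cedar | 26 mM | 4.00 equiv (fed, over 20 min) | 3.00 equiv | 1.30 mM | 26.0 mM | 25 min | all else is in the flask from the start; the feed brings no volume worth counting | 25 °C |
| larch | 26 mM | 4.00 equiv | 3.00 equiv | 1.30 mM | 26.0 mM | 25 min | everything together at the start at −5 °C, warmed to 25 °C at 20 min |  |

    starting material → open intermediate (k1 = 0.0051 s⁻¹, Ea1 = 82.0 kJ mol⁻¹)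
    first nucleophile + open intermediate → target (k2 = 0.19 M⁻¹ s⁻¹, Ea2 = 53.0 kJ mol⁻¹)
    second nucleophile + open intermediate → other capture product (k3 = 0.64 M⁻¹ s⁻¹, Ea3 = 43.0 kJ mol⁻¹)
    open intermediate → solvolysis product (k4 = 0.015 s⁻¹, Ea4 = 75.0 kJ mol⁻¹)
    open intermediate + capture agent → trapped intermediate (k5 = 0.0038 M⁻¹ s⁻¹, Ea5 = 65.0 kJ mol⁻¹)
    starting material + protic impurity → quenched substrate (k6 = 0.012 M⁻¹ s⁻¹, Ea6 = 70.0 kJ mol⁻¹)
    (constants at 25 °C)

- all constants are for 25 °C and move with temperature by the activation energies

- the flask that comes out highest in amount of other capture product, in percent of the starting material charged, or "all alike" when all lie within 1.5 percentage points (oak / maple / alder / birch / cedar / larch / all alike)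
- other capture product at the end, in percent of the starting material charged, oak
- other capture product at the end, in percent of the starting material charged, maple
- other capture product at the end, in percent of the starting material charged, alder
- other capture product at the end, in percent of the starting material charged, birch
- other capture product at the end, in percent of the starting material charged, cedar
- other capture product at the end, in percent of the starting material charged, larch

I build the flask up at 25 °C and count turnovers. I start the reckoning with opening and capture, which turn the charge into other capture product. Solvolysis is the next process: the second nucleophile at its full charge gives an exit frequency of 0.0499 s⁻¹ against 0.015 s⁻¹, so 76.9% of the open intermediate is captured. The protic impurity comes next: it takes 3.12 × 10⁻⁴ s⁻¹ against 0.0051 s⁻¹ for opening, so 94.2% of the starting material opens, and the product falls to 72.5% of the charge. I drop the capture agent, because its exit of 4.94 × 10⁻⁶ s⁻¹ is far smaller than solvolysis. The second nucleophile gives up part of its charge along the way, so I take the mean of its start and end, 87.9% of its charge, which lowers its exit to 0.0439 s⁻¹.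

The first nucleophile has an exit of 0.0198 s⁻¹ at full charge, and what counts is how much of it is present while the starting material opens. A steady feed from zero lasts a number of starting-material lifetimes, ν, and during opening the mean fraction of the feed present is (1 − e^−ν)/ν. The starting material is lost at 0.00541 s⁻¹, so the slow feed counts 6.49 lifetimes and gives 15.4%, while the quick feed counts 1.62 and gives 49.4%. The capture share, the second nucleophile's exit over the sum of the exits the open intermediate meets, is then 70.9% in cedar, 63.9% in birch and 55.8% with the first nucleophile at full charge.

Multiplying by the opening share gives 66.8% for cedar, 60.2% for birch and 52.6% for alder. Maple has the full first nucleophile, and I reckon that 3.03% of its starting material stands unopened at the end, which gives 51.0%. In oak and larch, opening runs at 1.26 × 10⁻⁴ s⁻¹ during the cold period, so I reckon that 17.0% stands unopened at the end. At the alder share, that gives 43.7% for oak and 43.7% for larch. My choice is cedar.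

The forecast says cedar, with 47.5% for oak, 52.2% for maple, 53.5% for alder, 61.3% for birch, 67% for cedar and 46.5% for larch, on the ground that the slow feed “keeps that competitor scarce while the starting material opens”. The simulation gives cedar as highest, with 46.9% for oak, 52.1% for maple, 53.8% for alder, 60.5% for birch, 66.8% for cedar and 46.0% for larch.

In cedar at 2.14 min, capture uses open intermediate 3.0 times as fast as solvolysis. Cedar has half of its capture done by 2.27 min, when 11.4% of the first nucleophile has been fed. For cedar kept at 40 °C, capture speeds up 2.30 times, solvolysis 4.26 times and opening 4.88 times, so the capture share falls from 70.9% to 60.5%, and with opening that predicts 57.7%. That flask gives 58.2%.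

The constants were set for the occasion; the flask was simulated.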